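**Retrosynthetic overview**

1. Labels (target): cycloheptane C1 [C(OH) carrying C2(=O)–C3=C4–C15], C5 [CH–O‑isovaleryl], C6 [CH–O of the lactone], C7, C8, C9 [CHOH], C10 [CH–C14H3]; lactone C11(=C13H2)–C12(=O)–O6.
2. Enabling feature: in the seven‑membered ring the C9 carbinol is next to C10, a CH that carries only the C14 methyl and sits on the fully substituted C1. This hydroxyl/methyl pair is the retron of a C9 aldehyde adding reductively to C10 of a C10=C14 vinyl sulfone held on C1, the sulfonyl group being a traceless activator that leaves C14 as CH3.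
3. Disconnections: lactone O6–C12 and the (Z)‑enone C2=O last, both by one MnO2 oxidation; C9–C10 by SmI2 ketyl–olefin 7‑exo cyclisation/desulfonylation of an acyclic aldehyde; C7–C11 by cuprate addition; C1–C10 by addition to a furanosid‑2‑ulose; C2–C3 by (Z)‑propenyl addition to a lactol.
4. Stereocentres: D‑xylose supplies C5 and C6 and, as a furanoside template, controls C1 and C7; C9 and C10 arise in the key step.
5. Ring order: no carbocycle until the cycloheptane is closed at C9–C10 (step 17); the γ‑lactone is closed last (step 19).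

Key step: step 17

Remark on the chemistry: sugar C1–C5 become target C2, C1, C5, C6, C7; three centres that disappear before the target are carried unassigned or as mixtures (arylidene acetal carbon in 3–5, anomeric carbon in 13, C2 carbinol in 14–23).

**Route**

Step 1
Reactants: 1 D‑xylose
Product: 3 methyl 3,5‑O‑(4‑methoxybenzylidene)‑β‑D‑xylofuranoside, via methyl β‑D‑xylofuranoside 2 (not isolated)
Conditions: AcCl (cat.), MeOH, rt; neutralise, evaporate; then 4‑MeOC6H4CH(OMe)2, CSA (cat.), MeCN, rt; β‑anomer separated by chromatography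
Reagents that add atoms: methanol (CO); 4‑methoxybenzaldehyde dimethyl acetal (COc1ccc(C(OC)OC)cc1)
Why: Kinetic Fischer glycosidation gives the furanoside, whose cis O3 and O5 close the six‑membered arylidene acetal and leave only O2 free; the sugar stereocentres are untouched.

Step 2
Reactants: 3 arylidene acetal
Product: 4 methyl 3,5‑O‑(4‑methoxybenzylidene)‑β‑D‑threo‑pentofuranosid‑2‑ulose
Conditions: Dess–Martin periodinane, pyridine, CH2Cl2, 0 °C → rt
Reagents that add atoms: none
Why: Dess–Martin oxidation of the single free secondary alcohol under buffered conditions that spare both acetals; no stereocentre is formed.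

Step 3
Reactants: 4 2‑ulose
Product: 5 methyl 2‑C‑(1,3‑dithian‑2‑yl)‑3,5‑O‑(4‑methoxybenzylidene)‑β‑D‑lyxofuranoside
Conditions: 1,3‑dithiane, n‑BuLi, THF, −30 °C; then 4, −78 °C; H2O
Reagents that add atoms: 1,3‑dithiane (C1CSCSC1)
Why: Corey–Seebach addition of 2‑lithio‑1,3‑dithiane to the ketone from the α‑face, the β‑face being covered by the cis‑fused dioxane ring and the β‑methoxy group, sets the tertiary carbinol (target C1) with OH cis to O3, as in classical branched‑sugar syntheses from uloses.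

Step 4
Reactants: 5 dithianyl carbinol
Product: 6 methyl 2‑C‑(1,3‑dithian‑2‑yl)‑3‑O‑(4‑methoxybenzyl)‑β‑D‑lyxofuranoside
Conditions: DIBAL‑H (4 equiv), CH2Cl2, −78 → 0 °C; Rochelle salt
Reagents that add atoms: none
Why: Reductive opening of the 4‑methoxybenzylidene acetal, with aluminium on the less hindered primary oxygen, leaves the PMB ether on secondary O3 (target O5) and frees the primary 5‑OH.

Step 5
Reactants: 6 primary alcohol
Product: 8 ethyl (E)‑enoate (methyl 5,6‑dideoxy‑2‑C‑(1,3‑dithian‑2‑yl)‑3‑O‑(4‑methoxybenzyl)‑β‑D‑lyxo‑hept‑5‑enofuranosiduronic acid ethyl ester), via aldehyde 7 (not isolated)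
Conditions: (COCl)2, DMSO, CH2Cl2, −78 °C; Et3N, −78 → 0 °C; then Ph3P=CHCO2Et, rt
Reagents that add atoms: ethyl (triphenylphosphoranylidene)acetate (CCOC(=O)C=P(c1ccccc1)(c1ccccc1)c1ccccc1)
Why: One‑flask Swern oxidation and Wittig reaction with the stabilised ylide give the (E)‑enoate (target C7=C8–C9) without isolating the epimerisable α‑alkoxy aldehyde.

Step 6
Reactants: 9 2‑bromoprop‑2‑en‑1‑ol
Product: 10 [(2‑bromoprop‑2‑en‑1‑yl)oxy](tert‑butyl)diphenylsilane
Conditions: TBDPSCl, imidazole, DMF, rt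
Reagents that add atoms: tert‑butyl(chloro)diphenylsilane (CC(C)(C)[Si](Cl)(c1ccccc1)c1ccccc1)
Why: Standard silylation; the acid‑stable TBDPS ether is chosen to survive step 9.

Step 7
Reactants: 8 ethyl (E)‑enoate; 10 bromoalkene
Product: 11 conjugate adduct (as 8, but C5 of the sugar = target C7 is sp3 and carries H, the CH2CO2Et arm and the 3‑(TBDPS‑oxy)prop‑1‑en‑2‑yl group)
Conditions: 10, t‑BuLi (2 equiv), Et2O, −78 °C; CuI (0.5 equiv); TMSCl, then 8, THF, −78 → −40 °C; 1 M HCl (aq), 0 °C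
Reagents that add atoms: none
Why: TMSCl‑accelerated conjugate addition of the alkenyl Gilman cuprate to the γ‑alkoxy (E)‑enoate anti to the ring oxygen (modified Felkin–Anh model, as for sugar‑derived γ‑alkoxy enoates) should set C7; TMSCl also masks the tertiary OH in situ so that no oxa‑Michael closure competes.

Step 8
Reactants: 11 ester
Product: 12 primary alcohol (C9 at the alcohol level)
Conditions: DIBAL‑H, CH2Cl2, −78 → 0 °C; Rochelle salt
Reagents that add atoms: none
Why: Ester reduction is done before the ring oxygen is released, so that the O6 alkoxide of step 10 finds no ester to lactonise onto.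

Step 9
Reactants: 12 methyl furanoside
Product: 13 lactol (anomers)
Conditions: 1 M HCl (aq)/THF (1:4), 50 °C
Reagents that add atoms: water (O)
Why: Acid hydrolysis of the methyl furanoside to the hemiacetal; the PMB ether, TBDPS ether and dithiane are stable to dilute aqueous acid.

Step 10
Reactants: 13 lactol
Product: 14 acyclic tetraol (C2–OH, C1–OH, C6–OH, C9–OH free; O5‑PMB; C1‑dithianyl; O12‑TBDPS; (Z)‑C3=C4)
Conditions: (Z)‑1‑bromopropene, t‑BuLi (2 equiv), Et2O, −78 °C; MgBr2·OEt2; then 13, THF, −78 °C → rt (5 equiv of reagent); H2O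
Reagents that add atoms: (Z)‑1‑bromoprop‑1‑ene (C/C=C\Br)
Why: Grignard addition to the open hydroxy‑aldehyde form of the lactol installs C3=C4–C15 on C2 and frees O6; halogen–lithium exchange and transmetalation go with retention, so the alkene stays (Z), and the new C2 carbinol centre is later oxidised away.

Step 11
Reactants: 14 tetraol
Product: 15 tetrakis(triethylsilyl) ether (O2, O1, O6, O9)
Conditions: TESOTf (6 equiv), 2,6‑lutidine, CH2Cl2, −78 → 0 °C
Reagents that add atoms: triethylsilyl trifluoromethanesulfonate (CC[Si](CC)(CC)OS(=O)(=O)C(F)(F)F)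
Why: The silyl triflate silylates the primary, both secondary and the tertiary hydroxyl; masking O1 also removes the one hydroxyl that could chelate samarium in step 17.

Step 12
Reactants: 15 dithiane
Product: 16 C10 aldehyde on quaternary C1
Conditions: MeI, CaCO3, MeCN/H2O (9:1), 45 °C
Reagents that add atoms: water (O)
Why: Alkylative dithiane hydrolysis under neutral conditions unmasks a non‑enolisable α‑silyloxy aldehyde and leaves the silyl ethers and alkenes alone.

Step 13
Reactants: 16 aldehyde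
Product: 17 (E)‑vinyl sulfone (C10=C14–SO2Ph)
Conditions: (EtO)2P(O)CH2SO2Ph, NaH, THF, 0 °C → rt
Reagents that add atoms: diethyl [(phenylsulfonyl)methyl]phosphonate (CCOP(=O)(CS(=O)(=O)c1ccccc1)OCC)
Why: Horner–Wadsworth–Emmons olefination gives the (E)‑vinyl sulfone, the radical acceptor of the key step.

Step 14
Reactants: 17 PMB ether
Product: 18 C5 alcohol
Conditions: DDQ, CH2Cl2/pH 7 buffer, 0 °C → rt
Reagents that add atoms: none
Why: Oxidative PMB cleavage frees only O5; silyl ethers, vinyl sulfone and the unactivated alkenes are inert.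

Step 15
Reactants: 18 C5 alcohol
Product: 19 C5 isovalerate
Conditions: isovaleric anhydride, DMAP, Et3N, CH2Cl2, rt
Reagents that add atoms: 3‑methylbutanoic anhydride (CC(C)CC(=O)OC(=O)CC(C)C)
Why: DMAP‑catalysed acylation of the single free hydroxyl places the isovalerate on O5 before the C9 hydroxyl exists.

Step 16
Reactants: 19 primary TES ether
Product: 20 C9 aldehyde (cyclisation precursor)
Conditions: (COCl)2, DMSO, CH2Cl2, −78 → −40 °C; Et3N, → 0 °C
Reagents that add atoms: none
Why: Swern conditions convert a primary TES ether directly into the aldehyde while secondary and tertiary TES ethers survive (known selective oxidation of primary TES ethers).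

Step 17
Reactants: 20 C9 aldehyde
Product: 22 silyl‑protected cycloheptanol carrying the C14 methyl, via cyclised sulfone 21 (not isolated)
Conditions: SmI2 (3 equiv), MeOH (4 equiv), THF, 0 °C, slow addition of 20 (0.005 M); then HMPA, SmI2 (6 equiv), −20 °C → rt
Reagents that add atoms: none
Why: SmI2 reduces the C9 aldehyde to a samarium ketyl that adds to C10, the β‑carbon of the (E)‑vinyl sulfone; the α‑sulfonyl radical is reduced to the carbanion and protonated by MeOH (21), and SmI2/HMPA then cleaves the C14–S bond so that C14 ends as the methyl group. The closest known reaction types are SmI2‑induced aldehyde–alkene reductive cyclisations onto acrylates and vinyl sulfones that close six‑ and seven‑membered rings, and the reductive desulfonylation of alkyl phenyl sulfones with SmI2/HMPA. One ring is closed, the cycloheptane, by radical 7‑exo‑trig attack of C9 on C10. C9 and C10 are set together: in the chair‑like transition state the O–Sm bond and the sulfonylvinyl arm are both pseudo‑equatorial, with samarium bridging the ketyl and a sulfonyl oxygen, which should give the trans C9–O/C10–C14 pair, and the fixed quaternary C1 chooses the face because its larger substituent, the branched C2 side chain, stays pseudo‑equatorial and so trans to C14. The step needs chemoselectivity for the aldehyde (isovalerate, silyl ethers and both unactivated alkenes are inert, and the ketyl could reach the 1,1‑disubstituted alkene only by 4‑exo or 5‑endo closure), 7‑exo over 8‑endo regioselectivity, secured by the polarity of the acceptor, and suppression of pinacol coupling by high dilution. The TES group on O1 prevents chelation to that oxygen, which would reverse the facial sense.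

Step 18
Reactants: 22 protected cycloheptanol
Product: 23 pentaol monoester (free O1, O2, O6, O9, O12; isovalerate on O5)
Conditions: HF·pyridine, pyridine, THF, 0 °C → rt
Reagents that add atoms: none
Why: Buffered acidic fluoride removes the four TES ethers and the TBDPS ether without base‑induced migration of the isovalerate.

Step 19
Reactants: 23 pentaol monoester
Product: 24 CNP0186412.2 (target)
Conditions: activated MnO2 (excess), CH2Cl2, rt
Reagents that add atoms: none
Why: MnO2 oxidises only the two allylic alcohols: the C2 carbinol gives the (Z)‑enone, and the C12 alcohol gives the enal, which the cis O6–H traps as a lactol that is oxidised on to the α‑methylene‑γ‑lactone; the saturated C9–OH and tertiary C1–OH stay.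

**Compound list**

1 | D‑xylose | O=C[C@H](O)[C@@H](O)[C@H](O)CO | starting material
2 | methyl β‑D‑xylofuranoside | CO[C@@H]1O[C@H](CO)[C@H](O)[C@H]1O | intermediate
3 | methyl 3,5‑O‑(4‑methoxybenzylidene)‑β‑D‑xylofuranoside | CO[C@@H]1O[C@@H]2COC(c3ccc(OC)cc3)O[C@@H]2[C@H]1O | intermediate
4 | methyl 3,5‑O‑(4‑methoxybenzylidene)‑β‑D‑threo‑pentofuranosid‑2‑ulose | CO[C@@H]1O[C@@H]2COC(c3ccc(OC)cc3)O[C@@H]2C1=O | intermediate
5 | methyl 2‑C‑(1,3‑dithian‑2‑yl)‑3,5‑O‑(4‑methoxybenzylidene)‑β‑D‑lyxofuranoside | CO[C@@H]1O[C@@H]2COC(c3ccc(OC)cc3)O[C@@H]2[C@@]1(O)C4SCCCS4 | intermediate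
6 | methyl 2‑C‑(1,3‑dithian‑2‑yl)‑3‑O‑(4‑methoxybenzyl)‑β‑D‑lyxofuranoside | CO[C@@H]1O[C@H](CO)[C@H](OCc2ccc(OC)cc2)[C@@]1(O)C3SCCCS3 | intermediate
7 | C5 aldehyde of 6 (pentodialdo‑1,4‑furanoside) | CO[C@@H]1O[C@H](C=O)[C@H](OCc2ccc(OC)cc2)[C@@]1(O)C3SCCCS3 | intermediate
8 | ethyl (E)‑enoate from 7 (hept‑5‑enofuranosiduronate) | CO[C@@H]1O[C@H](/C=C/C(=O)OCC)[C@H](OCc2ccc(OC)cc2)[C@@]1(O)C3SCCCS3 | intermediate
9 | 2‑bromoprop‑2‑en‑1‑ol | OCC(Br)=C | starting material
10 | [(2‑bromoprop‑2‑en‑1‑yl)oxy](tert‑butyl)diphenylsilane | C=C(Br)CO[Si](c1ccccc1)(c1ccccc1)C(C)(C)C | intermediate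
11 | conjugate adduct, ethyl ester (target C7 set) | CO[C@@H]1O[C@H]([C@@H](CC(=O)OCC)C(=C)CO[Si](c2ccccc2)(c2ccccc2)C(C)(C)C)[C@H](OCc2ccc(OC)cc2)[C@@]1(O)C3SCCCS3 | intermediate
12 | primary alcohol from 11 | CO[C@@H]1O[C@H]([C@@H](CCO)C(=C)CO[Si](c2ccccc2)(c2ccccc2)C(C)(C)C)[C@H](OCc2ccc(OC)cc2)[C@@]1(O)C3SCCCS3 | intermediate
13 | lactol from 12 (anomers) | OC1O[C@H]([C@@H](CCO)C(=C)CO[Si](c2ccccc2)(c2ccccc2)C(C)(C)C)[C@H](OCc2ccc(OC)cc2)[C@@]1(O)C3SCCCS3 | intermediate
14 | acyclic (Z)‑propenyl tetraol (C2 epimers) | C/C=C\C(O)[C@](O)(C1SCCCS1)[C@@H](OCc1ccc(OC)cc1)[C@H](O)[C@@H](CCO)C(=C)CO[Si](c1ccccc1)(c1ccccc1)C(C)(C)C | intermediate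
15 | tetrakis(triethylsilyl) ether of 14 | C/C=C\C(O[Si](CC)(CC)CC)[C@](O[Si](CC)(CC)CC)(C1SCCCS1)[C@@H](OCc1ccc(OC)cc1)[C@H](O[Si](CC)(CC)CC)[C@@H](CCO[Si](CC)(CC)CC)C(=C)CO[Si](c1ccccc1)(c1ccccc1)C(C)(C)C | intermediate
16 | C10 aldehyde | C/C=C\C(O[Si](CC)(CC)CC)[C@](O[Si](CC)(CC)CC)(C=O)[C@@H](OCc1ccc(OC)cc1)[C@H](O[Si](CC)(CC)CC)[C@@H](CCO[Si](CC)(CC)CC)C(=C)CO[Si](c1ccccc1)(c1ccccc1)C(C)(C)C | intermediate
17 | (E)‑vinyl sulfone, O5‑PMB | C/C=C\C(O[Si](CC)(CC)CC)[C@](O[Si](CC)(CC)CC)(/C=C/S(=O)(=O)c1ccccc1)[C@@H](OCc1ccc(OC)cc1)[C@H](O[Si](CC)(CC)CC)[C@@H](CCO[Si](CC)(CC)CC)C(=C)CO[Si](c1ccccc1)(c1ccccc1)C(C)(C)C | intermediate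
18 | vinyl sulfone, free C5–OH | C/C=C\C(O[Si](CC)(CC)CC)[C@](O[Si](CC)(CC)CC)(/C=C/S(=O)(=O)c1ccccc1)[C@@H](O)[C@H](O[Si](CC)(CC)CC)[C@@H](CCO[Si](CC)(CC)CC)C(=C)CO[Si](c1ccccc1)(c1ccccc1)C(C)(C)C | intermediate
19 | vinyl sulfone, C5 isovalerate | C/C=C\C(O[Si](CC)(CC)CC)[C@](O[Si](CC)(CC)CC)(/C=C/S(=O)(=O)c1ccccc1)[C@@H](OC(=O)CC(C)C)[C@H](O[Si](CC)(CC)CC)[C@@H](CCO[Si](CC)(CC)CC)C(=C)CO[Si](c1ccccc1)(c1ccccc1)C(C)(C)C | intermediate
20 | C9 aldehyde (cyclisation precursor) | C/C=C\C(O[Si](CC)(CC)CC)[C@](O[Si](CC)(CC)CC)(/C=C/S(=O)(=O)c1ccccc1)[C@@H](OC(=O)CC(C)C)[C@H](O[Si](CC)(CC)CC)[C@@H](CC=O)C(=C)CO[Si](c1ccccc1)(c1ccccc1)C(C)(C)C | intermediate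
21 | cyclised sulfone (C10–CH2SO2Ph) | C/C=C\C(O[Si](CC)(CC)CC)[C@]1(O[Si](CC)(CC)CC)[C@@H](CS(=O)(=O)c2ccccc2)[C@H](O)C[C@@H](C(=C)CO[Si](c2ccccc2)(c2ccccc2)C(C)(C)C)[C@@H](O[Si](CC)(CC)CC)[C@@H]1OC(=O)CC(C)C | intermediate
22 | silyl‑protected cycloheptanol with C14 methyl | C/C=C\C(O[Si](CC)(CC)CC)[C@]1(O[Si](CC)(CC)CC)[C@@H](C)[C@H](O)C[C@@H](C(=C)CO[Si](c2ccccc2)(c2ccccc2)C(C)(C)C)[C@@H](O[Si](CC)(CC)CC)[C@@H]1OC(=O)CC(C)C | intermediate
23 | pentaol monoester | C/C=C\C(O)[C@]1(O)[C@@H](C)[C@H](O)C[C@@H](C(=C)CO)[C@@H](O)[C@@H]1OC(=O)CC(C)C | intermediate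
24 | CNP0186412.2 | C=C1C(=O)O[C@@H]2[C@H]1C[C@@H](O)[C@H](C)[C@@](O)(C(=O)/C=C\C)[C@H]2OC(=O)CC(C)C | target

**Count and risks**

Total steps: 19. Longest linear sequence: 18 steps (1 → 24; step 6 is a one‑step side branch).

Steps most likely to fail:

Step 17 (ring closure). The 7‑exo radical closure may be too slow, so that the ketyl is simply reduced to the primary alcohol or dimerises, or the facial selectivity at C9/C10 may be poor. The fallback sets out from 20 and comes back at 22. The aldehyde is oxidised (NaClO2, NaH2PO4, 2‑methylbut‑2‑ene) to the carboxylic acid F1 and converted (PhSeSePh, PBu3) into the Se‑phenyl selenoester F2. F2 is cyclised as the acyl radical (Bu3SnH, AIBN, benzene, 80 °C, slow addition) to the C9 ketone F3; this is a 7‑exo acyl radical addition to the vinyl sulfone in which C10 stays epimerisable and should settle trans to the C2 side chain. SmI2/HMPA/i‑PrOH then reduces the ketone to the equatorial C9 alcohol and cleaves the sulfone, which gives 22.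

Step 7 (conjugate addition). The facial selectivity at C7 may be poor, or the tertiary alkoxide may close onto the enoate by oxa‑Michael addition. The fallback sets out from aldehyde 7 (made as in step 5) and comes back at 11. Horner–Wadsworth–Emmons reaction with ethyl 3‑(tert‑butyldiphenylsilyloxy)‑2‑(diethoxyphosphoryl)propanoate gives the trisubstituted enoate F4, and DIBAL‑H gives the allylic alcohol F5. A Johnson–Claisen rearrangement (MeC(OEt)3, cat. EtCO2H, 140 °C) then forms the C7–C8 bond through a chair transition state and delivers 11 with the exo‑methylene group already in place.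

Step 10 (lactol opening). The hindered lactol next to quaternary C1 may open and add sluggishly, and long exposure to excess reagent may erode the (Z)‑geometry. The fallback sets out from 13 and comes back at 14. Fétizon oxidation (Ag2CO3 on Celite, benzene, reflux) gives the γ‑lactone F6; (Z)‑propenyllithium at −78 °C adds once to give the hydroxy (Z)‑enone F7 (in equilibrium with its hemiketal); Luche reduction (NaBH4, CeCl3·7H2O, MeOH) gives 14.

**Further compounds**

F1 | step 17 | carboxylic acid from 20 (C9 as CO2H) | C/C=C\C(O[Si](CC)(CC)CC)[C@](O[Si](CC)(CC)CC)(/C=C/S(=O)(=O)c1ccccc1)[C@@H](OC(=O)CC(C)C)[C@H](O[Si](CC)(CC)CC)[C@@H](CC(=O)O)C(=C)CO[Si](c1ccccc1)(c1ccccc1)C(C)(C)C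
F2 | step 17 | Se‑phenyl selenoester of F1 | C/C=C\C(O[Si](CC)(CC)CC)[C@](O[Si](CC)(CC)CC)(/C=C/S(=O)(=O)c1ccccc1)[C@@H](OC(=O)CC(C)C)[C@H](O[Si](CC)(CC)CC)[C@@H](CC(=O)[Se]c1ccccc1)C(=C)CO[Si](c1ccccc1)(c1ccccc1)C(C)(C)C
F3 | step 17 | cyclised C9 ketone with C10–CH2SO2Ph | C/C=C\C(O[Si](CC)(CC)CC)[C@]1(O[Si](CC)(CC)CC)[C@@H](CS(=O)(=O)c2ccccc2)C(=O)C[C@@H](C(=C)CO[Si](c2ccccc2)(c2ccccc2)C(C)(C)C)[C@@H](O[Si](CC)(CC)CC)[C@@H]1OC(=O)CC(C)C
F4 | step 7 | trisubstituted ethyl enoate from aldehyde 7 | CO[C@@H]1O[C@H](/C=C(/C(=O)OCC)CO[Si](c2ccccc2)(c2ccccc2)C(C)(C)C)[C@H](OCc2ccc(OC)cc2)[C@@]1(O)C3SCCCS3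
F5 | step 7 | allylic alcohol from F4 | CO[C@@H]1O[C@H](/C=C(/CO)CO[Si](c2ccccc2)(c2ccccc2)C(C)(C)C)[C@H](OCc2ccc(OC)cc2)[C@@]1(O)C3SCCCS3
F6 | step 10 | γ‑lactone from lactol 13 | O=C1O[C@H]([C@@H](CCO)C(=C)CO[Si](c2ccccc2)(c2ccccc2)C(C)(C)C)[C@H](OCc2ccc(OC)cc2)[C@@]1(O)C3SCCCS3
F7 | step 10 | hydroxy (Z)‑enone from F6 | C/C=C\C(=O)[C@](O)(C1SCCCS1)[C@@H](OCc1ccc(OC)cc1)[C@H](O)[C@@H](CCO)C(=C)CO[Si](c1ccccc1)(c1ccccc1)C(C)(C)C
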